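The oxolane (numbered O1, C2 aryl, C3, C4, C5) is cut at the O1–C5 bond. Quaternary C4 carries one oxygen and two CH2 groups, ring C5 and benzylic C7', which is the substitution pattern of a 3-substituted oxetan-3-ol. In the key step a chiral phosphoric acid lets the C2 hydroxyl open the oxetane at one of its two diastereotopic CH2 carbons: one operation closes the oxolane, creates the C4 stereocentre and frees the other CH2 as a hydroxymethyl handle for C7'. The precursor is the acyclic syn-aldol diol (1S,2R)-3-benzyloxy-1-(3,4-dimethoxyphenyl)-2-(3-hydroxyoxetan-3-yl)propan-1-ol, built from oxetan-3-one and veratraldehyde by two aldol reactions on one Evans imide.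

Key step: step 7

Remark: oxolanes are named with the numbering above (the spiro-epoxide by spiro nomenclature). The sense of induction in step 7 is not assigned in advance, and the first run shows which antipode of the acid is needed.

**Step 1**
Reactants: 1 (S)-3-acetyl-4-benzyloxazolidin-2-one; 2 oxetan-3-one
Product: 5 (S)-4-benzyl-3-[2-(3-hydroxyoxetan-3-yl)acetyl]oxazolidin-2-one, via lithium enolate 3 (not isolated), via lithium aldolate 4 (not isolated)
Conditions: LiN(SiMe3)2, THF, −78 °C; then 2, −78 °C; AcOH quench at −78 °C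
Reagents that add atoms: none
Why: Acetate aldol addition of the lithium imide enolate to a strained, highly electrophilic and hardly enolisable ketone; the ketone is symmetric, so no stereocentre arises, and the cold acidic quench forestalls retro-aldol cleavage and acyl transfer.

**Step 2**
Reactants: 5 (S)-4-benzyl-3-[2-(3-hydroxyoxetan-3-yl)acetyl]oxazolidin-2-one
Product: 6 (S)-4-benzyl-3-{2-[3-(triethylsilyloxy)oxetan-3-yl]acetyl}oxazolidin-2-one
Conditions: Et3SiOTf, 2,6-lutidine, CH2Cl2, −78 → 0 °C
Reagents that add atoms: triethylsilyl trifluoromethanesulfonate, CC[Si](CC)(CC)OS(=O)(=O)C(F)(F)F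
Why: Silyl triflate silylation of a tertiary alcohol under hindered-base buffering masks the hydroxyl that would otherwise bind boron in step 3; the low temperature keeps the Lewis-acidic silyl triflate from touching the oxetane.

**Step 3**
Reactants: 6 (S)-4-benzyl-3-{2-[3-(triethylsilyloxy)oxetan-3-yl]acetyl}oxazolidin-2-one; 7 veratraldehyde (3,4-dimethoxybenzaldehyde)
Product: 10 (S)-4-benzyl-3-{(2R,3S)-3-(3,4-dimethoxyphenyl)-3-hydroxy-2-[3-(triethylsilyloxy)oxetan-3-yl]propanoyl}oxazolidin-2-one, via Z-boron enolate 8 (not isolated), via boron aldolate 9 (not isolated)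
Conditions: Bu2BOTf, i-Pr2NEt, CH2Cl2, −78 → 0 °C; then 7, −78 → 0 °C; pH 7 buffer, MeOH, 30% H2O2, 0 °C
Reagents that add atoms: none
Why: Evans syn-aldol reaction, in which soft enolisation gives the Z-boron enolate that adds to the aldehyde through a chair Zimmerman–Traxler transition state on the face away from the benzyl group of the (S)-auxiliary, setting the carbinol centre (future C2, S) and the α-centre (future C3) in the syn relation; β-elimination of the silyloxy group is disfavoured because it would place an sp2 carbon in the four-membered ring.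

**Step 4**
Reactants: 10 (S)-4-benzyl-3-{(2R,3S)-3-(3,4-dimethoxyphenyl)-3-hydroxy-2-[3-(triethylsilyloxy)oxetan-3-yl]propanoyl}oxazolidin-2-one
Product: 11 (1S,2R)-1-(3,4-dimethoxyphenyl)-2-[3-(triethylsilyloxy)oxetan-3-yl]propane-1,3-diol
Conditions: LiBH4, MeOH (1 equiv), THF, 0 °C
Reagents that add atoms: none
Why: Reductive cleavage of the N-acyl oxazolidinone by LiBH4, assisted by the free β-hydroxyl, should deliver the primary alcohol without touching the two stereocentres, the silyl ether or the oxetane.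

**Step 5**
Reactants: 11 (1S,2R)-1-(3,4-dimethoxyphenyl)-2-[3-(triethylsilyloxy)oxetan-3-yl]propane-1,3-diol
Product: 12 (1S,2R)-3-(benzyloxy)-1-(3,4-dimethoxyphenyl)-2-[3-(triethylsilyloxy)oxetan-3-yl]propan-1-ol
Conditions: Ag2O (1.5 equiv), BnBr (1.1 equiv), CH2Cl2, rt, dark
Reagents that add atoms: benzyl bromide, BrCc1ccccc1
Why: Ag2O-mediated Williamson etherification should alkylate the unhindered primary hydroxyl in preference to the secondary benzylic one, which is flanked by the branched C3 carbon, and the non-basic medium excludes silyl migration.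

**Step 6**
Reactants: 12 (1S,2R)-3-(benzyloxy)-1-(3,4-dimethoxyphenyl)-2-[3-(triethylsilyloxy)oxetan-3-yl]propan-1-ol
Product: 13 (1S,2R)-3-(benzyloxy)-1-(3,4-dimethoxyphenyl)-2-(3-hydroxyoxetan-3-yl)propan-1-ol
Conditions: Bu4NF, THF, 0 °C → rt; aq. NH4Cl
Reagents that add atoms: none
Why: Fluoride-induced desilylation frees the tertiary oxetanol; the benzyl ether, the oxetane and the benzylic alcohol are inert to Bu4NF.

**Step 7**
Reactants: 13 (1S,2R)-3-(benzyloxy)-1-(3,4-dimethoxyphenyl)-2-(3-hydroxyoxetan-3-yl)propan-1-ol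
Product: 14 (2S,3R,4R)-3-[(benzyloxy)methyl]-2-(3,4-dimethoxyphenyl)-4-(hydroxymethyl)oxolan-4-ol
Conditions: TRIP [3,3'-bis(2,4,6-triisopropylphenyl)-1,1'-binaphthyl-2,2'-diyl hydrogen phosphate] (10 mol %; enantiomer chosen for (4R)-14), PhMe (0.05 M), 4 Å MS, 25–40 °C
Reagents that add atoms: none
Why: The acid hydrogen-bonds or protonates the oxetane oxygen while its phosphoryl oxygen accepts the proton of the C2 hydroxyl, so both reacting groups sit in one chiral assembly and the C2 oxygen displaces the activated C–O bond at a methylene carbon from the backside, driven by release of the four-ring strain. The closest known reaction type is the chiral-phosphoric-acid-catalysed intramolecular desymmetrising opening of 3,3-disubstituted oxetanes by a tethered hydroxyl. The single ring closes in the 5-exo-tet mode: O1–C5 forms and the departing oxetane oxygen ends outside the ring as the hydroxymethyl group on C4. The one new stereocentre, C4 (R), is defined by which of the two diastereotopic CH2 groups is attacked, and this choice is made by the chiral pocket of the catalyst acting on top of the modest bias of the C2 and C3 centres. The step needs site selectivity among the oxygens and between the two CH2 groups: the primary oxygen is capped as its benzyl ether, the tertiary hydroxyl could reach an oxetane carbon only through a three-membered transition state, and only the secondary hydroxyl has the 5-exo geometry. C2 and C3 stay untouched because oxygen is the nucleophile and no bond to either carbon is broken, and a weak acid in a non-polar solvent should not ionise the benzylic C2–O bond.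

**Step 8**
Reactants: 14 (2S,3R,4R)-3-[(benzyloxy)methyl]-2-(3,4-dimethoxyphenyl)-4-(hydroxymethyl)oxolan-4-ol
Product: 16 (3R,6S,7R)-7-[(benzyloxy)methyl]-6-(3,4-dimethoxyphenyl)-1,5-dioxaspiro[2.4]heptane, via primary tosylate 15 (not isolated)
Conditions: TsCl, Et3N, Bu2SnO (2 mol %), CH2Cl2, 0 °C → rt; then K2CO3, MeOH, rt
Reagents that add atoms: none
Why: Regioselective sulfonylation of the primary hydroxyl (tin-acetal catalysis) followed by intramolecular Williamson displacement by the tertiary alkoxide gives the spiro-epoxide; the C4–O bond is never broken, so C4 keeps its configuration.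

**Step 9**
Reactants: 17 4-bromo-2-methoxyphenol
Product: 18 1-(benzyloxy)-4-bromo-2-methoxybenzene
Conditions: BnBr, K2CO3, DMF, rt
Reagents that add atoms: benzyl bromide, BrCc1ccccc1
Why: Williamson etherification of a phenol; the benzyl ether makes the aryl bromide fit for Grignard formation and falls in the last step together with the other benzyl group.

**Step 10**
Reactants: 16 (3R,6S,7R)-7-[(benzyloxy)methyl]-6-(3,4-dimethoxyphenyl)-1,5-dioxaspiro[2.4]heptane; 18 1-(benzyloxy)-4-bromo-2-methoxybenzene
Product: 21 (2S,3R,4S)-4-[4-(benzyloxy)-3-methoxybenzyl]-3-[(benzyloxy)methyl]-2-(3,4-dimethoxyphenyl)oxolan-4-ol, via aryl Grignard reagent 19 (not isolated), via bromomagnesium alkoxide 20 (not isolated)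
Conditions: 18, Mg, THF, reflux; then CuI (10 mol %), 16, THF, −30 → 0 °C; aq. NH4Cl
Reagents that add atoms: none
Why: Copper-catalysed opening of a 2,2-disubstituted epoxide by an aryl Grignard reagent takes place at the unsubstituted CH2 terminus in SN2 fashion, which forms the C7'–aryl bond and leaves the configuration of C4 untouched.

**Step 11**
Reactants: 21 (2S,3R,4S)-4-[4-(benzyloxy)-3-methoxybenzyl]-3-[(benzyloxy)methyl]-2-(3,4-dimethoxyphenyl)oxolan-4-ol
Product: 22 (2S,3R,4S)-4-[4-(benzyloxy)-3-methoxybenzyl]-3-[(benzyloxy)methyl]-2-(3,4-dimethoxyphenyl)oxolan-4-yl acetate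
Conditions: Ac2O, Et3N, DMAP (1 equiv), CH2Cl2, rt → 40 °C
Reagents that add atoms: acetic anhydride, CC(=O)OC(C)=O
Why: DMAP-catalysed (Steglich-type) acylation is the standard way to esterify a hindered tertiary alcohol, and since no other free hydroxyl is present the reaction can be pushed without loss of selectivity.

**Step 12**
Reactants: 22 (2S,3R,4S)-4-[4-(benzyloxy)-3-methoxybenzyl]-3-[(benzyloxy)methyl]-2-(3,4-dimethoxyphenyl)oxolan-4-yl acetate
Product: 23 (2S,3R,4S)-2-(3,4-dimethoxyphenyl)-4-(4-hydroxy-3-methoxybenzyl)-3-(hydroxymethyl)oxolan-4-yl acetate (CNP0310348.1)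
Conditions: H2 (1 atm), 10% Pd/C, EtOAc, rt
Reagents that add atoms: none
Why: Catalytic hydrogenolysis cleaves the aryl and the alkyl benzyl ether under neutral conditions, which avoids migration of the acetyl group from the tertiary to the freed primary oxygen; the reaction is stopped at complete debenzylation to spare the benzylic C2–O1 bond.

**Compound list**

1 | (S)-3-acetyl-4-benzyloxazolidin-2-one | CC(=O)N1[C@@H](Cc2ccccc2)COC1=O | starting material
2 | oxetan-3-one | O=C1COC1 | starting material
3 | lithium enolate of 1 | [Li]OC(=C)N1[C@@H](Cc2ccccc2)COC1=O | intermediate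
4 | lithium aldolate of 5 | [Li]OC1(CC(=O)N2[C@@H](Cc3ccccc3)COC2=O)COC1 | intermediate
5 | (S)-4-benzyl-3-[2-(3-hydroxyoxetan-3-yl)acetyl]oxazolidin-2-one | O=C(CC1(O)COC1)N2[C@@H](Cc3ccccc3)COC2=O | intermediate
6 | (S)-4-benzyl-3-{2-[3-(triethylsilyloxy)oxetan-3-yl]acetyl}oxazolidin-2-one | CC[Si](CC)(CC)OC1(CC(=O)N2[C@@H](Cc3ccccc3)COC2=O)COC1 | intermediate
7 | veratraldehyde (3,4-dimethoxybenzaldehyde) | COc1ccc(C=O)cc1OC | starting material
8 | Z-dibutylboron enolate of 6 | CCCCB(CCCC)O/C(=C\C1(O[Si](CC)(CC)CC)COC1)N2[C@@H](Cc3ccccc3)COC2=O | intermediate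
9 | dibutylboron aldolate of 10 | COc1ccc(cc1OC)[C@@H](OB(CCCC)CCCC)[C@@H](C(=O)N2[C@@H](Cc3ccccc3)COC2=O)C4(O[Si](CC)(CC)CC)COC4 | intermediate
10 | (S)-4-benzyl-3-{(2R,3S)-3-(3,4-dimethoxyphenyl)-3-hydroxy-2-[3-(triethylsilyloxy)oxetan-3-yl]propanoyl}oxazolidin-2-one | COc1ccc(cc1OC)[C@@H](O)[C@@H](C(=O)N2[C@@H](Cc3ccccc3)COC2=O)C4(O[Si](CC)(CC)CC)COC4 | intermediate
11 | (1S,2R)-1-(3,4-dimethoxyphenyl)-2-[3-(triethylsilyloxy)oxetan-3-yl]propane-1,3-diol | COc1ccc(cc1OC)[C@@H](O)[C@@H](CO)C2(O[Si](CC)(CC)CC)COC2 | intermediate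
12 | (1S,2R)-3-(benzyloxy)-1-(3,4-dimethoxyphenyl)-2-[3-(triethylsilyloxy)oxetan-3-yl]propan-1-ol | COc1ccc(cc1OC)[C@@H](O)[C@@H](COCc2ccccc2)C3(O[Si](CC)(CC)CC)COC3 | intermediate
13 | (1S,2R)-3-(benzyloxy)-1-(3,4-dimethoxyphenyl)-2-(3-hydroxyoxetan-3-yl)propan-1-ol | COc1ccc(cc1OC)[C@@H](O)[C@@H](COCc2ccccc2)C3(O)COC3 | intermediate
14 | (2S,3R,4R)-3-[(benzyloxy)methyl]-2-(3,4-dimethoxyphenyl)-4-(hydroxymethyl)oxolan-4-ol | OC[C@@]1(O)CO[C@H](c2ccc(OC)c(OC)c2)[C@H]1COCc3ccccc3 | intermediate
15 | [(2S,3R,4S)-3-[(benzyloxy)methyl]-2-(3,4-dimethoxyphenyl)-4-hydroxyoxolan-4-yl]methyl 4-methylbenzenesulfonate | Cc1ccc(cc1)S(=O)(=O)OC[C@@]2(O)CO[C@H](c3ccc(OC)c(OC)c3)[C@H]2COCc4ccccc4 | intermediate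
16 | (3R,6S,7R)-7-[(benzyloxy)methyl]-6-(3,4-dimethoxyphenyl)-1,5-dioxaspiro[2.4]heptane | O1C[C@]12CO[C@H](c3ccc(OC)c(OC)c3)[C@H]2COCc4ccccc4 | intermediate
17 | 4-bromo-2-methoxyphenol | COc1cc(Br)ccc1O | starting material
18 | 1-(benzyloxy)-4-bromo-2-methoxybenzene | COc1cc(Br)ccc1OCc2ccccc2 | intermediate
19 | [4-(benzyloxy)-3-methoxyphenyl]magnesium bromide | COc1cc([Mg]Br)ccc1OCc2ccccc2 | intermediate
20 | bromomagnesium alkoxide of 21 | COc1cc(C[C@@]2(O[Mg]Br)CO[C@H](c3ccc(OC)c(OC)c3)[C@H]2COCc4ccccc4)ccc1OCc5ccccc5 | intermediate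
21 | (2S,3R,4S)-4-[4-(benzyloxy)-3-methoxybenzyl]-3-[(benzyloxy)methyl]-2-(3,4-dimethoxyphenyl)oxolan-4-ol | COc1cc(C[C@@]2(O)CO[C@H](c3ccc(OC)c(OC)c3)[C@H]2COCc4ccccc4)ccc1OCc5ccccc5 | intermediate
22 | (2S,3R,4S)-4-[4-(benzyloxy)-3-methoxybenzyl]-3-[(benzyloxy)methyl]-2-(3,4-dimethoxyphenyl)oxolan-4-yl acetate | COc1cc(C[C@@]2(OC(C)=O)CO[C@H](c3ccc(OC)c(OC)c3)[C@H]2COCc4ccccc4)ccc1OCc5ccccc5 | intermediate
23 | (2S,3R,4S)-2-(3,4-dimethoxyphenyl)-4-(4-hydroxy-3-methoxybenzyl)-3-(hydroxymethyl)oxolan-4-yl acetate (CNP0310348.1) | COc1cc(C[C@@]2(OC(C)=O)CO[C@H](c3ccc(OC)c(OC)c3)[C@H]2CO)ccc1O | target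

**Step count**

Total step count: 12. Longest linear sequence: 11 steps (steps 1–8 and 10–12, from 1 and 2 to 23); step 9 is a one-step side branch.

**Steps most likely to fail**

Step 7. The acid may fail to discriminate between the two diastereotopic oxetane CH2 groups, because its preference is opposed to, or too weak against, the bias of C2 and C3, so that C4 forms as a mixture. Partial ionisation at the electron-rich benzylic C2 is a second, smaller hazard. The fallback replaces catalyst control by substrate control. Setting out from 13, the ring is closed without regard to C4 by an achiral acid (diphenyl hydrogen phosphate, CH2Cl2, rt) to give the C4-epimeric mixture of oxolane diols F1. Glycol cleavage (NaIO4, THF/H2O) converges both epimers on (2S,3R)-3-[(benzyloxy)methyl]-2-(3,4-dimethoxyphenyl)oxolan-4-one F2. Wittig methylenation (Ph3PCH3Br, KOt-Bu, THF, 0 °C) gives (2S,3R)-3-[(benzyloxy)methyl]-2-(3,4-dimethoxyphenyl)-4-methylideneoxolane F3. Dihydroxylation (OsO4 cat., N-methylmorpholine N-oxide, acetone/H2O) on the face opposite the C3 benzyloxymethyl group should then give diol 14, where the route is rejoined.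

Step 3. Addition of the congested boron enolate, whose α-carbon bears a fully substituted oxetane carbon, may be slow or incomplete. Syn or facial selectivity may erode in a crowded transition state, and the boron Lewis acid may open the oxetane. The fallback replaces the aldol addition by acylation and reduction. Setting out from 2, the enantiomeric imide (R)-3-acetyl-4-benzyloxazolidin-2-one F4 (purchased) is taken through the conditions of steps 1 and 2 to the hydroxy imide F5 and its triethylsilyl ether F6. Deprotonation with NaN(SiMe3)2 (THF, −78 °C) and C-acylation with 3,4-dimethoxybenzoyl chloride should give the β-keto imide F7. A chelated metal enolate reacts on the face opposite to that used by the boron enolate, hence the (R)-auxiliary for the same C3 configuration. Chelation-controlled reduction with Zn(BH4)2 (CH2Cl2/Et2O, −20 °C) should give the syn hydroxy imide F8. LiBH4 cleavage as in step 4 then gives diol 11, where the route is rejoined.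

Step 11. Acylation of the congested tertiary hydroxyl may stay incomplete, and forcing the conditions invites elimination. The fallback acylates the metal alkoxide in place of the free alcohol. Setting out from the bromomagnesium alkoxide 20, generated from 16 and 19 exactly as in step 10, the mixture is not quenched but treated in the same flask with excess Ac2O (THF, 0 °C → rt). This should acetylate the alkoxide oxygen directly and give 22, where the route is rejoined.

**Further compounds**

F1 | step 7 | (2S,3R)-3-[(benzyloxy)methyl]-2-(3,4-dimethoxyphenyl)-4-(hydroxymethyl)oxolan-4-ol, mixture of C4 epimers | OCC1(O)CO[C@H](c2ccc(OC)c(OC)c2)[C@H]1COCc3ccccc3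
F2 | step 7 | (2S,3R)-3-[(benzyloxy)methyl]-2-(3,4-dimethoxyphenyl)oxolan-4-one | O=C1CO[C@H](c2ccc(OC)c(OC)c2)[C@H]1COCc3ccccc3
F3 | step 7 | (2S,3R)-3-[(benzyloxy)methyl]-2-(3,4-dimethoxyphenyl)-4-methylideneoxolane | C=C1CO[C@H](c2ccc(OC)c(OC)c2)[C@H]1COCc3ccccc3
F4 | step 3 | (R)-3-acetyl-4-benzyloxazolidin-2-one (purchased) | CC(=O)N1[C@H](Cc2ccccc2)COC1=O
F5 | step 3 | (R)-4-benzyl-3-[2-(3-hydroxyoxetan-3-yl)acetyl]oxazolidin-2-one | O=C(CC1(O)COC1)N2[C@H](Cc3ccccc3)COC2=O
F6 | step 3 | (R)-4-benzyl-3-{2-[3-(triethylsilyloxy)oxetan-3-yl]acetyl}oxazolidin-2-one | CC[Si](CC)(CC)OC1(CC(=O)N2[C@H](Cc3ccccc3)COC2=O)COC1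
F7 | step 3 | (R)-4-benzyl-3-{(2S)-3-(3,4-dimethoxyphenyl)-3-oxo-2-[3-(triethylsilyloxy)oxetan-3-yl]propanoyl}oxazolidin-2-one | COc1ccc(cc1OC)C(=O)[C@@H](C(=O)N2[C@H](Cc3ccccc3)COC2=O)C4(O[Si](CC)(CC)CC)COC4
F8 | step 3 | (R)-4-benzyl-3-{(2R,3S)-3-(3,4-dimethoxyphenyl)-3-hydroxy-2-[3-(triethylsilyloxy)oxetan-3-yl]propanoyl}oxazolidin-2-one | COc1ccc(cc1OC)[C@@H](O)[C@@H](C(=O)N2[C@H](Cc3ccccc3)COC2=O)C4(O[Si](CC)(CC)CC)COC4
F0 | step 11 | none | none
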